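## Retrosynthetic overview

1. The strategy rests on ring A of flavone unit I (C4a–C5–C6–C7–C8–C8a). It is pentasubstituted, and its most crowded bond is C8–O to C4' of the apigenin unit II (double-primed locants). C4a and C8a map onto two adjacent ring carbons of a 2-anisyl-4-pyranone. C8, C7, C6 and C5 map onto an aryloxy β-ketoester side chain.
2. Endgame: the O7''-benzyl group is removed, and before that O7 is methylated selectively, because both 5-hydroxyls are chelated to their C4 carbonyls.
3. Key disconnection: C4a–C5, a Dieckmann-type benzannulation, which leads back to methyl 4-aryloxy-3-oxo-4-(6-anisyl-4-oxopyran-2-yl)butanoate.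
4. The β-ketoester comes from the α-aryloxy acid by malonate homologation. The acid comes from CO2 and the aryloxymethylpyranone. The future C8–O bond is made by SN2 of the 4'-phenoxide of 7-O-benzylapigenin on a bromomethylpyranone.
5. Ring order: unit II is bought as apigenin. Ring C of unit I (the pyranone) is built first from acetylacetone and methyl anisate. Ring A of unit I is closed last.

Key step: step 8

Remark: the target has no stereocentre and no stable atropisomerism about the diaryl ether, so it is achiral. Compounds 9, 11 and 12 carry one enolisable centre, are handled as racemates, and lose that centre in step 8.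

## Route

**Step 1**
Reactants: 1 acetylacetone; 2 methyl 4-methoxybenzoate
Product: 3 1-(4-methoxyphenyl)hexane-1,3,5-trione
Conditions: NaH (4 equiv), DME, reflux; then aq. HCl
Reagents that add atoms: none
Why: Claisen-type terminal aroylation of a β-diketone (Hauser dianion chemistry), in which excess NaH makes the terminal carbanion of sodio-acetylacetone, the non-enolisable ester acylates it, and the product is shielded from further attack as its disodium salt.

**Step 2**
Reactants: 3 1-(4-methoxyphenyl)hexane-1,3,5-trione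
Product: 4 2-(4-methoxyphenyl)-6-methyl-4H-pyran-4-one
Conditions: conc. H2SO4, 0 °C; ice
Reagents that add atoms: none
Why: Acid-mediated cyclodehydration of a 1,3,5-triketone to a 4-pyranone, in which a terminal enol oxygen adds to the protonated distal carbonyl and water is lost, while the cold acid leaves the aryl methyl ether intact.

**Step 3**
Reactants: 4 2-(4-methoxyphenyl)-6-methyl-4H-pyran-4-one
Product: 5 2-(bromomethyl)-6-(4-methoxyphenyl)-4H-pyran-4-one
Conditions: NBS (1.05 equiv), AIBN (cat.), PhCF3, reflux, hν
Reagents that add atoms: N-bromosuccinimide, O=C1CCC(=O)N1Br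
Why: Wohl–Ziegler bromination at the γ-methyl group of an enone (as with crotonates and 2-methylchromones), where the non-polar medium and the initiator should hold back ionic bromination at the pyranone CH positions and on the anisyl ring.

**Step 4**
Reactants: 6 apigenin
Product: 7 7-O-benzylapigenin [7-(benzyloxy)-5-hydroxy-2-(4-hydroxyphenyl)-4H-chromen-4-one]
Conditions: BnBr (1.0 equiv), K2CO3 (1.0 equiv), DMF, rt
Reagents that add atoms: benzyl bromide, BrCc1ccccc1
Why: Williamson etherification under acidity control, since 7-OH is the most acidic phenol of apigenin and 5-OH is hydrogen-bonded to C4=O, so one equivalent of base and halide should benzylate O7 and leave 4'-OH free.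

**Step 5**
Reactants: 5 2-(bromomethyl)-6-(4-methoxyphenyl)-4H-pyran-4-one; 7 7-O-benzylapigenin
Product: 8 7-(benzyloxy)-5-hydroxy-2-(4-{[6-(4-methoxyphenyl)-4-oxo-4H-pyran-2-yl]methoxy}phenyl)-4H-chromen-4-one
Conditions: K2CO3 (1.5 equiv), DMF, rt
Reagents that add atoms: none
Why: SN2 Williamson etherification at a primary allylic-type bromide (as with chlorokojic acid), in which only the unchelated 4'-phenoxide of 7 is nucleophilic, so the later crowded C8–O bond is made at an unhindered sp3 carbon.

**Step 6**
Reactants: 8 aryloxymethylpyranone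
Product: 9 (±)-2-{4-[7-(benzyloxy)-5-hydroxy-4-oxo-4H-chromen-2-yl]phenoxy}-2-[6-(4-methoxyphenyl)-4-oxo-4H-pyran-2-yl]acetic acid
Conditions: LiHMDS (3 equiv), THF/DMPU, −78 °C; CO2 (g), −78 → −20 °C; cold 1 M HCl; used without delay
Reagents that add atoms: carbon dioxide, O=C=O
Why: Vinylogous enolate carboxylation, in which the first equivalent of base gives the 5''-phenoxide, the next removes a side-chain proton as in known γ-deprotonations of 2-alkyl-4-pyranones, and CO2 is taken up at the exocyclic carbon because that restores the pyranone; CO2 is preferred to a malonyl chloride, whose acidic CH2 would only quench the dienolate.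

**Step 7**
Reactants: 9 α-aryloxy acid; 10 potassium methyl malonate
Product: 12 methyl (±)-4-{4-[7-(benzyloxy)-5-hydroxy-4-oxo-4H-chromen-2-yl]phenoxy}-4-[6-(4-methoxyphenyl)-4-oxo-4H-pyran-2-yl]-3-oxobutanoate, via acyl imidazolide 11 (not isolated)
Conditions: CDI (1.1 equiv), THF, rt; then 10 (2 equiv), MgCl2, Et3N, MeCN, rt; 1 M HCl
Reagents that add atoms: 1,1'-carbonyldiimidazole, O=C(n1ccnc1)n1ccnc1 (its imidazolyl group stands in 11 only)
Why: Masamune–Brooks homologation, in which the acyl imidazolide C-acylates the magnesium enolate of the malonate half ester and decarboxylation gives the β-ketoester under nearly neutral conditions; the method also tolerates malonic half acids of similar α-acidity.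

**Step 8**
Reactants: 12 aryloxy β-ketoester
Product: 14 8-{4-[7-(benzyloxy)-5-hydroxy-4-oxo-4H-chromen-2-yl]phenoxy}-5,7-dihydroxy-2-(4-methoxyphenyl)-4H-chromen-4-one, via trione tautomer 13 (not isolated)
Conditions: DBU (3 equiv), dry DMF, 4 Å MS, rt → 70 °C; cold 1 M HCl
Reagents that add atoms: none
Why: Proposed new method: DBU should remove the most acidic carbon-bound proton of 12, the C8–H flanked by the C7 ketone, the aryloxy group and the pyranone, and the anion is delocalised through C8a=C4a onto the pyranone carbonyl (a 2-alkylidene-2H-pyran-4-olate), so ring carbon C4a gains enolate α-character while the C6 methylene and the ester remain un-ionised and electrophilic. C4a adds to the ester carbonyl C5 in a 6-(enolexo)-exo-trig Dieckmann-type closure that forms C4a–C5, methoxide leaves to give 13, and loss of the C4a–H with enolisation of the C5 and C7 carbonyls gives aromatic ring A irreversibly. The closest known reaction types are the Claisen cyclisation of 3,5,7-triketo esters to acylphloroglucinols and the side-chain dienolate chemistry of 2-alkyl-4-pyranones, which normally reacts at the exocyclic carbon. Reaction at C4a and not at C8 is enforced by ring size, because attack from C8 would give a cyclobutanone, and aldol or 2-pyranone closures are shut off because the other polyketide carbonyls are locked in the pyranone. A non-nucleophilic, non-chelating base with sieves to bind methanol is chosen because a metal-chelated Z-enolate of the β-ketoester would hold C5 trans to C8 and because alkoxide would start retro-Claisen loss of the malonyl unit. No stereocentre is formed, the labile one at C8 vanishes, and the 8-position of the ether is fixed by the chain.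

**Step 9**
Reactants: 14 5,7-dihydroxy-8-aryloxy biflavone 7''-benzyl ether
Product: 15 8-{4-[7-(benzyloxy)-5-hydroxy-4-oxo-4H-chromen-2-yl]phenoxy}-5-hydroxy-7-methoxy-2-(4-methoxyphenyl)-4H-chromen-4-one
Conditions: MeI (1.1 equiv), K2CO3 (1.1 equiv), acetone, reflux
Reagents that add atoms: iodomethane, CI
Why: Selective Williamson methylation, since 7-OH is the only unchelated and the most acidic phenol, whereas 5-OH and 5''-OH are hydrogen-bonded to their C4 carbonyls and are known to resist one equivalent of MeI/K2CO3.

**Step 10**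
Reactants: 15 7-O-methyl 7''-O-benzyl biflavone
Product: 16 target, 8-[4-(5,7-dihydroxy-4-oxo-4H-chromen-2-yl)phenoxy]-5-hydroxy-7-methoxy-2-(4-methoxyphenyl)-4H-chromen-4-one
Conditions: H2 (1 atm), 10% Pd/C, THF/MeOH, rt
Reagents that add atoms: none
Why: Catalytic hydrogenolysis of an aryl benzyl ether, under which the flavone C2=C3 bonds, the diaryl ether and the methyl ethers are inert at atmospheric pressure.

## Compound list

1 | acetylacetone | CC(=O)CC(C)=O | starting material
2 | methyl 4-methoxybenzoate | COC(=O)c1ccc(OC)cc1 | starting material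
3 | 1-(4-methoxyphenyl)hexane-1,3,5-trione | COc1ccc(cc1)C(=O)CC(=O)CC(C)=O | intermediate
4 | 2-(4-methoxyphenyl)-6-methyl-4H-pyran-4-one | COc1ccc(cc1)-c1cc(=O)cc(C)o1 | intermediate
5 | 2-(bromomethyl)-6-(4-methoxyphenyl)-4H-pyran-4-one | COc1ccc(cc1)-c1cc(=O)cc(CBr)o1 | intermediate
6 | apigenin | O=c1cc(-c2ccc(O)cc2)oc2cc(O)cc(O)c12 | starting material
7 | 7-O-benzylapigenin | Oc1ccc(cc1)-c1cc(=O)c2c(O)cc(OCc3ccccc3)cc2o1 | intermediate
8 | aryloxymethylpyranone (4'-O-pyranonylmethyl-7-O-benzylapigenin) | COc1ccc(cc1)-c1cc(=O)cc(COc2ccc(cc2)-c2cc(=O)c3c(O)cc(OCc4ccccc4)cc3o2)o1 | intermediate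
9 | (±)-α-aryloxy-α-(6-anisyl-4-oxopyran-2-yl)acetic acid | COc1ccc(cc1)-c1cc(=O)cc(o1)C(Oc1ccc(cc1)-c1cc(=O)c2c(O)cc(OCc3ccccc3)cc2o1)C(O)=O | intermediate
10 | potassium methyl malonate | [K+].COC(=O)CC([O-])=O | starting material
11 | acyl imidazolide of 9 (racemic, not isolated) | COc1ccc(cc1)-c1cc(=O)cc(o1)C(Oc1ccc(cc1)-c1cc(=O)c2c(O)cc(OCc3ccccc3)cc2o1)C(=O)n1ccnc1 | intermediate
12 | methyl (±)-4-aryloxy-3-oxo-4-(6-anisyl-4-oxopyran-2-yl)butanoate | COC(=O)CC(=O)C(Oc1ccc(cc1)-c1cc(=O)c2c(O)cc(OCc3ccccc3)cc2o1)c1cc(=O)cc(o1)-c1ccc(OC)cc1 | intermediate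
13 | 8-aryloxy-2-anisyl-4aH-chromene-4,5,7(6H)-trione tautomer (not isolated) | COc1ccc(cc1)C1=CC(=O)C2C(=O)CC(=O)C(Oc3ccc(cc3)-c3cc(=O)c4c(O)cc(OCc5ccccc5)cc4o3)=C2O1 | intermediate
14 | 5,7-dihydroxy-8-aryloxy biflavone 7''-benzyl ether | COc1ccc(cc1)-c1cc(=O)c2c(O)cc(O)c(Oc3ccc(cc3)-c3cc(=O)c4c(O)cc(OCc5ccccc5)cc4o3)c2o1 | intermediate
15 | 5-hydroxy-7-methoxy-8-aryloxy biflavone 7''-benzyl ether | COc1ccc(cc1)-c1cc(=O)c2c(O)cc(OC)c(Oc3ccc(cc3)-c3cc(=O)c4c(O)cc(OCc5ccccc5)cc4o3)c2o1 | intermediate
16 | CNP0259871.0 | COc1ccc(-c2cc(=O)c3c(O)cc(OC)c(Oc4ccc(-c5cc(=O)c6c(O)cc(O)cc6o5)cc4)c3o2)cc1 | target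

## Step count and risk

Total step count: 10.
Longest linear sequence: 9 steps (steps 1–3 and 5–10).

**Step 8 (Proposed new method).**
- The strongly delocalised anion may fail to attack the ester.
- Liberated methanol or methoxide may cleave the C7–C8 bond by retro-Claisen reaction or open the pyranone.
- The fallback uses known chemistry and makes the C8–O bond on a finished arene by Ullmann-type coupling. It sets out from 6 and 7 and comes back at 16.
- Apigenin 6 is permethylated (Me2SO4, K2CO3, acetone, reflux) to 5,7,4'-tri-O-methylapigenin F1.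
- F1 is iodinated at its most electron-rich position (NIS, TFA, MeCN) to 8-iodo-5,7,4'-trimethoxyflavone F2.
- Copper-catalysed etherification of F2 with the 4'-phenol of 7 (CuI, N,N-dimethylglycine, Cs2CO3, dioxane, 100 °C) should give the 5-O-methyl 7''-O-benzyl biflavone ether F3.
- BCl3 (CH2Cl2, −78 → 0 °C) then removes the chelation-activated 5-O-methyl group and the benzyl ether together to give 16.

**Step 6.**
- The dilithio salt of 8 may be poorly soluble, and deprotonation may be incomplete.
- Proton transfer between product and dienolate may limit conversion.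
- The acid may decarboxylate on acidification.
- The fallback moves the strong-base step onto the small pyranone and makes the ether at an α-bromo ester. It sets out from 4 (with 7) and comes back at 9, passing by steps 3 and 5.
- Compound 4 is deprotonated (LiHMDS, 2.2 equiv, THF, −78 °C) and trapped with Boc2O to give tert-butyl [6-(4-methoxyphenyl)-4-oxo-4H-pyran-2-yl]acetate F4.
- NBS brominates the doubly activated methylene to give tert-butyl bromo[6-(4-methoxyphenyl)-4-oxo-4H-pyran-2-yl]acetate F5.
- K2CO3/DMF with 7 gives the tert-butyl α-aryloxy ester F6.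
- TFA/CH2Cl2 at 0 °C releases 9.

**Step 3.**
- Ionic bromination at the pyranone CH positions or on the anisyl ring, and over-bromination of the methyl group, may compete with the radical chain.
- The fallback replaces halogenation by oxidation and a redox condensation. It sets out from 4 and comes back at 8.
- Riley oxidation (SeO2, dioxane, reflux) gives 6-(4-methoxyphenyl)-4-oxo-4H-pyran-2-carbaldehyde F7.
- NaBH4 (MeOH, 0 °C) reduces only the aldehyde to 2-(hydroxymethyl)-6-(4-methoxyphenyl)-4H-pyran-4-one F8.
- A Mitsunobu reaction of F8 with the 4'-phenol of 7 (PPh3, DIAD, THF) gives 8.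

## Further compounds

F1 | step 8 | 5,7,4'-tri-O-methylapigenin | COc1ccc(cc1)-c1cc(=O)c2c(OC)cc(OC)cc2o1
F2 | step 8 | 8-iodo-5,7,4'-trimethoxyflavone | COc1ccc(cc1)-c1cc(=O)c2c(OC)cc(OC)c(I)c2o1
F3 | step 8 | 5-O-methyl 7''-O-benzyl biflavone ether | COc1ccc(cc1)-c1cc(=O)c2c(OC)cc(OC)c(Oc3ccc(cc3)-c3cc(=O)c4c(O)cc(OCc5ccccc5)cc4o3)c2o1
F4 | step 6 | tert-butyl [6-(4-methoxyphenyl)-4-oxo-4H-pyran-2-yl]acetate | COc1ccc(cc1)-c1cc(=O)cc(CC(=O)OC(C)(C)C)o1
F5 | step 6 | tert-butyl bromo[6-(4-methoxyphenyl)-4-oxo-4H-pyran-2-yl]acetate (racemic) | COc1ccc(cc1)-c1cc(=O)cc(o1)C(Br)C(=O)OC(C)(C)C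
F6 | step 6 | tert-butyl α-aryloxy ester of 9 (racemic) | COc1ccc(cc1)-c1cc(=O)cc(o1)C(Oc1ccc(cc1)-c1cc(=O)c2c(O)cc(OCc3ccccc3)cc2o1)C(=O)OC(C)(C)C
F7 | step 3 | 6-(4-methoxyphenyl)-4-oxo-4H-pyran-2-carbaldehyde | COc1ccc(cc1)-c1cc(=O)cc(C=O)o1
F8 | step 3 | 2-(hydroxymethyl)-6-(4-methoxyphenyl)-4H-pyran-4-one | COc1ccc(cc1)-c1cc(=O)cc(CO)o1
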